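**Plan**

1. Retrosynthesis: first cut the malate ester C–O bond, then the bond between the carboxyl-bearing methine C1′ (the exocyclic carbon on C2 of the 5-oxooxolane ring) and chain carbon C2′, then the ester bridge that delivers the chain, and last the bond from ring C2 to its ring CH2CH2CO arm.
2. Feature used: the CO2H on methine C1′ lies α to the bond to be made, so it can serve as a temporary ester bridge to a 1-alken-3-ol carrying the whole C10 chain. An ester-enolate [3,3] shift then turns the bridge C–O bond into the C1′–C2′ bond and the bridge into that very carboxyl group. Ring atoms O1 and C2, with the C2 carboxyl, are held meanwhile as a 1,3-dioxolan-4-one, which leaves the bridging ester as the only ester able to rearrange.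
3. Forward order: L-malic acid → cis-2-tert-butyl-dioxolanone → Michael addition to tert-butyl acrylate (quaternary carbon) → ester with the (R)-allylic alcohol made from octane-1,8-diol → rearrangement (chain joined) → hydrogenation of the sacrificial alkene → acid unmasking, in which the oxolane (γ-lactone) ring closes last → malate ester.
4. Stereochemistry: ring C2 (S) comes from L-malic acid by self-regeneration of its stereocentre. Methine C1′ (R) comes by 1,3-chirality transfer through a chair transition state from a sacrificial carbinol centre, which is set by Sharpless kinetic resolution and erased in the rearrangement. The malate centre (R) comes from D-malic acid.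

Key step: step 8

Remark: the target is read as (2S) at oxolane C2, (1R) at the side-chain methine and (R) in the malate unit; both enantiomers of malic acid and of diisopropyl tartrate are taken as commercial.

**Step 1**
Reactants: 1 (S)-malic acid
Product: 2 2-[(2S,4S)-2-tert-butyl-5-oxo-1,3-dioxolan-4-yl]acetic acid (cis)
Conditions: t-BuCHO, TsOH (cat.), H2SO4 (cat.), pentane, reflux, Dean–Stark; recrystallisation
Reagents that add atoms: pivalaldehyde CC(C)(C)C=O
Why: Acid-catalysed acetalisation of the α-hydroxy acid unit with water removal gives the 2-tert-butyl-1,3-dioxolan-4-one, the cis isomer being favoured at equilibrium and purified by crystallisation, so that the malic acid stereocentre is stored in the new acetal centre (self-regeneration of stereocentres).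

**Step 2**
Reactants: 2 2-[(2S,4S)-2-tert-butyl-5-oxo-1,3-dioxolan-4-yl]acetic acid
Product: 3 2-[(2S,4S)-4-(3-tert-butoxy-3-oxopropyl)-2-tert-butyl-5-oxo-1,3-dioxolan-4-yl]acetic acid
Conditions: LiN(SiMe3)2 (2.2 equiv), THF, −78 °C; tert-butyl acrylate (1.05 equiv), −78 °C; 1 M HCl
Reagents that add atoms: tert-butyl acrylate C=CC(=O)OC(C)(C)C
Why: The dilithium species (carboxylate plus ring enolate) undergoes Michael addition to the acrylate on the enolate face anti to the tert-butyl group, which replaces the former hydrogen with retention and sets the (S) quaternary carbon, while the carboxylate shields the CH2 arm from deprotonation.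

**Step 3**
Reactants: 4 octane-1,8-diol
Product: 5 8-[(tert-butyldimethylsilyl)oxy]octan-1-ol
Conditions: NaH (1.0 equiv), THF, 23 °C; t-BuMe2SiCl (1.0 equiv)
Reagents that add atoms: tert-butyldimethylsilyl chloride CC(C)(C)[Si](C)(C)Cl
Why: Monosilylation of a symmetrical diol through its monosodium alkoxide (O-silylation with one equivalent of chlorosilane) differentiates the two chain ends.

**Step 4**
Reactants: 5 8-[(tert-butyldimethylsilyl)oxy]octan-1-ol
Product: 6 8-[(tert-butyldimethylsilyl)oxy]octanal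
Conditions: TEMPO (cat.), PhI(OAc)2, CH2Cl2, 23 °C
Reagents that add atoms: none
Why: TEMPO-catalysed oxidation (oxoammonium mechanism) stops at the aldehyde and leaves the silyl ether untouched.

**Step 5**
Reactants: 6 8-[(tert-butyldimethylsilyl)oxy]octanal
Product: 7 rac-10-[(tert-butyldimethylsilyl)oxy]dec-1-en-3-ol
Conditions: CH2=CHMgBr, THF, −78 → 0 °C; aq. NH4Cl
Reagents that add atoms: vinylmagnesium bromide C=C[Mg]Br
Why: Grignard 1,2-addition to the aldehyde gives the racemic vinyl carbinol, whose stereocentre is resolved in the next step.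

**Step 6**
Reactants: 7 rac-10-[(tert-butyldimethylsilyl)oxy]dec-1-en-3-ol
Product: 8 (3R)-10-[(tert-butyldimethylsilyl)oxy]dec-1-en-3-ol
Conditions: Ti(OiPr)4 (cat.), L-(+)-diisopropyl tartrate (cat.), t-BuOOH (0.6 equiv), 4 Å MS, CH2Cl2, −20 °C
Reagents that add atoms: none
Why: Sharpless kinetic resolution, in which the L-(+)-tartrate catalyst epoxidises the (S)-enantiomer of a 1-alken-3-ol much faster, so the (R)-alcohol should be recovered unchanged in high enantiomeric purity at slightly over half conversion.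

**Step 7**
Reactants: 3 2-[(2S,4S)-4-(3-tert-butoxy-3-oxopropyl)-2-tert-butyl-5-oxo-1,3-dioxolan-4-yl]acetic acid; 8 (3R)-10-[(tert-butyldimethylsilyl)oxy]dec-1-en-3-ol
Product: 9 (3R)-10-[(tert-butyldimethylsilyl)oxy]dec-1-en-3-yl 2-[(2S,4S)-4-(3-tert-butoxy-3-oxopropyl)-2-tert-butyl-5-oxo-1,3-dioxolan-4-yl]acetate
Conditions: DCC, DMAP (cat.), CH2Cl2, 0 → 23 °C
Reagents that add atoms: none
Why: Steglich esterification (carbodiimide activation, acyl transfer by DMAP) joins the two fragments through the temporary ester; the carbinol C–O bond is not broken, so its (R) configuration is retained.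

**Step 8**
Reactants: 9 (3R)-10-[(tert-butyldimethylsilyl)oxy]dec-1-en-3-yl 2-[(2S,4S)-4-(3-tert-butoxy-3-oxopropyl)-2-tert-butyl-5-oxo-1,3-dioxolan-4-yl]acetate
Product: 12 (2R,4E)-2-[(2S,4S)-4-(3-tert-butoxy-3-oxopropyl)-2-tert-butyl-5-oxo-1,3-dioxolan-4-yl]-12-[(tert-butyldimethylsilyl)oxy]dodec-4-enoic acid, via bis(trimethylsilyl) ketene acetal 10 (not isolated), via trimethylsilyl ester 11 (not isolated)
Conditions: Me3SiCl/Et3N, THF, −78 °C; LiN(iPr)2 (3 equiv), −78 °C (internal quench); then 23 → 60 °C; aq. citric acid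
Reagents that add atoms: none
Why: Kinetic deprotonation of the bridging ester through the cyclic six-membered lithium amide transition state (bulky quaternary α-substituent, THF without polar cosolvent) should give the E(O) enolate, which is trapped at once as silyl ketene acetal 10 and then undergoes a concerted [3,3]-sigmatropic shift through a chair array in which the (CH2)7OSi chain on the carbinol carbon is equatorial and the ester C–O bond breaks as the new C–C bond forms, giving silyl ester 11 and, after mild acidic work-up, acid 12. The closest known reaction type is the Ireland–Claisen rearrangement of esters of enantioenriched secondary 1-alken-3-ols, which proceeds with 1,3-chirality transfer and E-alkene formation. No ring is closed, since the six-membered array exists only in the pericyclic transition state and the ester tether ends up as the new carboxyl group. The new methine stereocentre is controlled by the (R)-carbinol centre of the tether together with the E(O) ketene acetal geometry, which in the chair places the new bond on the face that gives the (2R) acid, while the adjacent dioxolanone carbon is quaternary and cannot epimerise. The step needs site selectivity (secured because the dioxolanone has no α-hydrogen and the tert-butyl ester, although also silylated by the excess base, carries no allyl group and reverts to the ester on work-up), control of ketene acetal geometry and of chair over boat (secured by LiN(iPr)2 in THF and the acyclic allyl unit), and suppression of β-elimination of the acetal oxygen (secured by silylation at −78 °C before warming).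

**Step 9**
Reactants: 12 (2R,4E)-2-[(2S,4S)-4-(3-tert-butoxy-3-oxopropyl)-2-tert-butyl-5-oxo-1,3-dioxolan-4-yl]-12-[(tert-butyldimethylsilyl)oxy]dodec-4-enoic acid
Product: 13 (2R)-2-[(2S,4S)-4-(3-tert-butoxy-3-oxopropyl)-2-tert-butyl-5-oxo-1,3-dioxolan-4-yl]-12-[(tert-butyldimethylsilyl)oxy]dodecanoic acid
Conditions: H2 (1 atm), Pd/C, EtOAc, 23 °C
Reagents that add atoms: none
Why: Heterogeneous hydrogenation saturates the disubstituted alkene left by the rearrangement, no stereocentre being affected and the silyl ether, tert-butyl ester and dioxolanone being inert.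

**Step 10**
Reactants: 13 (2R)-2-[(2S,4S)-4-(3-tert-butoxy-3-oxopropyl)-2-tert-butyl-5-oxo-1,3-dioxolan-4-yl]-12-[(tert-butyldimethylsilyl)oxy]dodecanoic acid
Product: 15 (2S)-2-[(1R)-1-carboxy-11-hydroxyundecyl]-5-oxooxolane-2-carboxylic acid, via open hydroxy triacid 14 (not isolated)
Conditions: 3 M HCl, 1,4-dioxane–H2O, 80 °C; concentrate
Reagents that add atoms: water O
Why: Hot aqueous acid hydrolyses the dioxolanone (releasing pivalaldehyde), the tert-butyl ester and the silyl ether, and the γ-hydroxy acid so revealed closes the five-membered lactone (5-exo-trig acyl substitution by the tertiary hydroxyl) without touching either stereocentre.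

**Step 11**
Reactants: 16 (R)-malic acid
Product: 17 (3R)-2,5-dioxooxolan-3-yl trifluoroacetate
Conditions: (CF3CO)2O, neat, 0 → 23 °C; evaporate
Reagents that add atoms: trifluoroacetic anhydride O=C(OC(=O)C(F)(F)F)C(F)(F)F
Why: Trifluoroacetic anhydride acylates the hydroxyl and dehydrates the diacid to the cyclic anhydride, a known activation of malic acid that keeps the stereocentre.

**Step 12**
Reactants: 15 (2S)-2-[(1R)-1-carboxy-11-hydroxyundecyl]-5-oxooxolane-2-carboxylic acid; 17 (3R)-2,5-dioxooxolan-3-yl trifluoroacetate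
Product: 19 (2S)-2-[(1R)-1-carboxy-11-{[(2R)-3-carboxy-2-hydroxypropanoyl]oxy}undecyl]-5-oxooxolane-2-carboxylic acid, via O-trifluoroacetyl ester 18 (not isolated)
Conditions: 17 (2–3 equiv), THF, 23 → 40 °C; then H2O–THF, 23 °C
Reagents that add atoms: none
Why: Alcoholysis of the anhydride by the primary alcohol should occur at the carbonyl next to the trifluoroacetoxy-bearing carbon, giving the ester at the carboxyl adjacent to the carbinol carbon with a free distal acid, and mild hydrolysis then removes the labile trifluoroacetate; without base the free carboxyl groups of 15 are not acylated.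

**Compound list**

1 | (S)-malic acid | OC(=O)C[C@H](O)C(=O)O | starting material
2 | 2-[(2S,4S)-2-tert-butyl-5-oxo-1,3-dioxolan-4-yl]acetic acid | OC(=O)C[C@@H]1O[C@H](C(C)(C)C)OC1=O | intermediate
3 | 2-[(2S,4S)-4-(3-tert-butoxy-3-oxopropyl)-2-tert-butyl-5-oxo-1,3-dioxolan-4-yl]acetic acid | OC(=O)C[C@]1(CCC(=O)OC(C)(C)C)O[C@H](C(C)(C)C)OC1=O | intermediate
4 | octane-1,8-diol | OCCCCCCCCO | starting material
5 | 8-[(tert-butyldimethylsilyl)oxy]octan-1-ol | OCCCCCCCCO[Si](C)(C)C(C)(C)C | intermediate
6 | 8-[(tert-butyldimethylsilyl)oxy]octanal | O=CCCCCCCCO[Si](C)(C)C(C)(C)C | intermediate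
7 | rac-10-[(tert-butyldimethylsilyl)oxy]dec-1-en-3-ol | C=CC(O)CCCCCCCO[Si](C)(C)C(C)(C)C | intermediate
8 | (3R)-10-[(tert-butyldimethylsilyl)oxy]dec-1-en-3-ol | C=C[C@H](O)CCCCCCCO[Si](C)(C)C(C)(C)C | intermediate
9 | (3R)-10-[(tert-butyldimethylsilyl)oxy]dec-1-en-3-yl 2-[(2S,4S)-4-(3-tert-butoxy-3-oxopropyl)-2-tert-butyl-5-oxo-1,3-dioxolan-4-yl]acetate | C=C[C@H](OC(=O)C[C@]1(CCC(=O)OC(C)(C)C)O[C@H](C(C)(C)C)OC1=O)CCCCCCCO[Si](C)(C)C(C)(C)C | intermediate
10 | bis(trimethylsilyl) ketene acetal of 9, E(O) geometry at the allylic ester, tert-butyl ester silylated as a spectator | C=C[C@H](O/C(O[Si](C)(C)C)=C\[C@]1(CC=C(O[Si](C)(C)C)OC(C)(C)C)O[C@H](C(C)(C)C)OC1=O)CCCCCCCO[Si](C)(C)C(C)(C)C | intermediate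
11 | trimethylsilyl ester of the rearranged (2R,4E)-acid, spectator ketene acetal still in place | C[Si](C)(C)OC(=O)[C@H](C/C=C/CCCCCCCO[Si](C)(C)C(C)(C)C)[C@]1(CC=C(O[Si](C)(C)C)OC(C)(C)C)O[C@H](C(C)(C)C)OC1=O | intermediate
12 | (2R,4E)-2-[(2S,4S)-4-(3-tert-butoxy-3-oxopropyl)-2-tert-butyl-5-oxo-1,3-dioxolan-4-yl]-12-[(tert-butyldimethylsilyl)oxy]dodec-4-enoic acid | OC(=O)[C@H](C/C=C/CCCCCCCO[Si](C)(C)C(C)(C)C)[C@]1(CCC(=O)OC(C)(C)C)O[C@H](C(C)(C)C)OC1=O | intermediate
13 | (2R)-2-[(2S,4S)-4-(3-tert-butoxy-3-oxopropyl)-2-tert-butyl-5-oxo-1,3-dioxolan-4-yl]-12-[(tert-butyldimethylsilyl)oxy]dodecanoic acid | OC(=O)[C@H](CCCCCCCCCCO[Si](C)(C)C(C)(C)C)[C@]1(CCC(=O)OC(C)(C)C)O[C@H](C(C)(C)C)OC1=O | intermediate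
14 | (1R,2S)-2-hydroxy-1-(10-hydroxydecyl)butane-1,2,4-tricarboxylic acid (open hydroxy triacid) | OC(=O)[C@H](CCCCCCCCCCO)[C@](O)(C(=O)O)CCC(=O)O | intermediate
15 | (2S)-2-[(1R)-1-carboxy-11-hydroxyundecyl]-5-oxooxolane-2-carboxylic acid | OC(=O)[C@H](CCCCCCCCCCO)[C@]1(C(=O)O)CCC(=O)O1 | intermediate
16 | (R)-malic acid | OC(=O)C[C@@H](O)C(=O)O | starting material
17 | (3R)-2,5-dioxooxolan-3-yl trifluoroacetate | O=C1C[C@@H](OC(=O)C(F)(F)F)C(=O)O1 | intermediate
18 | O-trifluoroacetyl ester of 19 | O=C(O)C[C@@H](OC(=O)C(F)(F)F)C(=O)OCCCCCCCCCC[C@@H](C(=O)O)[C@]1(C(=O)O)CCC(=O)O1 | intermediate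
19 | (2S)-2-[(1R)-1-carboxy-11-{[(2R)-3-carboxy-2-hydroxypropanoyl]oxy}undecyl]-5-oxooxolane-2-carboxylic acid | O=C(O)C[C@@H](O)C(=O)OCCCCCCCCCC[C@@H](C(=O)O)[C@]1(C(=O)O)CCC(=O)O1 | target

**Count and risks**

Total step count: 12. Longest linear sequence: 9 steps (steps 3, 4, 5, 6, 7, 8, 9, 10 and 12).

Most likely to fail, in this order:

Step 8. What may go wrong: erosion of the E(O) ketene acetal geometry or partial reaction through a boat, either of which lowers the diastereoselectivity at the new methine; β-elimination of the enolate with opening of the dioxolanone before silylation; condensation of the tert-butyl ester enolate onto the bridging ester. The fallback sets out from 3 and 7 and comes back at 13, replacing the rearrangement by an auxiliary-controlled intermolecular alkylation. Acid 3 is converted through its pivaloyl mixed anhydride (t-BuCOCl, Et3N) with lithiated (4R)-4-benzyl-1,3-oxazolidin-2-one into (4R)-4-benzyl-3-{2-[(2S,4S)-4-(3-tert-butoxy-3-oxopropyl)-2-tert-butyl-5-oxo-1,3-dioxolan-4-yl]acetyl}-1,3-oxazolidin-2-one F1. The racemic alcohol 7, for which no resolution is then needed, is converted with PBr3 under allylic transposition into {[(8E)-10-bromodec-8-en-1-yl]oxy}(tert-butyl)dimethylsilane F2. NaN(SiMe3)2 at −78 °C enolises only the imide, giving the chelated Z-enolate, and Evans alkylation with F2 on the face opposite the benzyl group should give the (2R,4E)-alkylated imide F3. H2 over Pd/C gives the saturated imide F4, and LiOH/H2O2 at 0 °C removes the auxiliary from the exocyclic carbonyl to give 13, the hindered dioxolanone and the tert-butyl ester being expected to survive.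

Step 2. What may go wrong: anionic oligomerisation of the acrylate by the adduct enolate, or sluggish addition of the aggregated dianion followed by its decomposition on warming. The fallback sets out from 2 and comes back at 15. The same dianion is alkylated with allyl bromide, a reactive electrophile that alkylates dioxolanone enolates reliably, to give 2-[(2S,4S)-2-tert-butyl-5-oxo-4-(prop-2-en-1-yl)-1,3-dioxolan-4-yl]acetic acid F5. Steglich esterification with 8 gives the allylic ester F6, whose rearrangement under the step 8 conditions, now with a single enolisable ester, gives the dienoic acid F7. 9-BBN in excess hydroborates only the monosubstituted alkene, and NaBO3·4H2O oxidation gives the primary alcohol F8. H2 over Pd/C gives the saturated hydroxy acid F9, and TEMPO/PhI(OAc)2 in MeCN–H2O oxidises the primary alcohol to give the diacid F10, which under the step 10 conditions gives 15.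

Step 12. What may go wrong: attack of the alcohol at the distal anhydride carbonyl, giving the wrongly linked ester, and acyl scrambling with the two free carboxyl groups, which would complicate purification of a polar triacid. The fallback sets out from 15 and comes back at 19, fixing the ester linkage by carboxylate alkylation instead of acylation. Both carboxyl groups of 15 are benzylated (BnBr, KHCO3, DMF) to give benzyl (2S)-2-[(1R)-1-(benzyloxycarbonyl)-11-hydroxyundecyl]-5-oxooxolane-2-carboxylate F11, and the primary alcohol is converted (I2, PPh3, imidazole) into the corresponding primary iodide F12. Commercial D-aspartic acid 4-benzyl ester is diazotised (NaNO2, aq. H2SO4, retention) to (2R)-4-(benzyloxy)-2-hydroxy-4-oxobutanoic acid F13. Its caesium carboxylate (Cs2CO3, DMF) is alkylated by F12 to give the tribenzyl ester F14, and H2 over Pd/C then gives 19.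

**Further compounds**

F1 | step 8 | (4R)-4-benzyl-3-{2-[(2S,4S)-4-(3-tert-butoxy-3-oxopropyl)-2-tert-butyl-5-oxo-1,3-dioxolan-4-yl]acetyl}-1,3-oxazolidin-2-one | O=C1OC[C@@H](Cc2ccccc2)N1C(=O)C[C@]3(CCC(=O)OC(C)(C)C)O[C@H](C(C)(C)C)OC3=O
F2 | step 8 | {[(8E)-10-bromodec-8-en-1-yl]oxy}(tert-butyl)dimethylsilane | BrC/C=C/CCCCCCCO[Si](C)(C)C(C)(C)C
F3 | step 8 | (4R)-4-benzyl-3-[(2R,4E)-2-{(2S,4S)-4-(3-tert-butoxy-3-oxopropyl)-2-tert-butyl-5-oxo-1,3-dioxolan-4-yl}-12-{(tert-butyldimethylsilyl)oxy}dodec-4-enoyl]-1,3-oxazolidin-2-one | O=C1OC[C@@H](Cc2ccccc2)N1C(=O)[C@H](C/C=C/CCCCCCCO[Si](C)(C)C(C)(C)C)[C@]3(CCC(=O)OC(C)(C)C)O[C@H](C(C)(C)C)OC3=O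
F4 | step 8 | (4R)-4-benzyl-3-[(2R)-2-{(2S,4S)-4-(3-tert-butoxy-3-oxopropyl)-2-tert-butyl-5-oxo-1,3-dioxolan-4-yl}-12-{(tert-butyldimethylsilyl)oxy}dodecanoyl]-1,3-oxazolidin-2-one | O=C1OC[C@@H](Cc2ccccc2)N1C(=O)[C@H](CCCCCCCCCCO[Si](C)(C)C(C)(C)C)[C@]3(CCC(=O)OC(C)(C)C)O[C@H](C(C)(C)C)OC3=O
F5 | step 2 | 2-[(2S,4S)-2-tert-butyl-5-oxo-4-(prop-2-en-1-yl)-1,3-dioxolan-4-yl]acetic acid | OC(=O)C[C@]1(CC=C)O[C@H](C(C)(C)C)OC1=O
F6 | step 2 | (3R)-10-[(tert-butyldimethylsilyl)oxy]dec-1-en-3-yl 2-[(2S,4S)-2-tert-butyl-5-oxo-4-(prop-2-en-1-yl)-1,3-dioxolan-4-yl]acetate | C=C[C@H](OC(=O)C[C@]1(CC=C)O[C@H](C(C)(C)C)OC1=O)CCCCCCCO[Si](C)(C)C(C)(C)C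
F7 | step 2 | (2R,4E)-2-[(2S,4S)-2-tert-butyl-5-oxo-4-(prop-2-en-1-yl)-1,3-dioxolan-4-yl]-12-[(tert-butyldimethylsilyl)oxy]dodec-4-enoic acid | OC(=O)[C@H](C/C=C/CCCCCCCO[Si](C)(C)C(C)(C)C)[C@]1(CC=C)O[C@H](C(C)(C)C)OC1=O
F8 | step 2 | (2R,4E)-2-[(2S,4S)-2-tert-butyl-4-(3-hydroxypropyl)-5-oxo-1,3-dioxolan-4-yl]-12-[(tert-butyldimethylsilyl)oxy]dodec-4-enoic acid | OC(=O)[C@H](C/C=C/CCCCCCCO[Si](C)(C)C(C)(C)C)[C@]1(CCCO)O[C@H](C(C)(C)C)OC1=O
F9 | step 2 | (2R)-2-[(2S,4S)-2-tert-butyl-4-(3-hydroxypropyl)-5-oxo-1,3-dioxolan-4-yl]-12-[(tert-butyldimethylsilyl)oxy]dodecanoic acid | OC(=O)[C@H](CCCCCCCCCCO[Si](C)(C)C(C)(C)C)[C@]1(CCCO)O[C@H](C(C)(C)C)OC1=O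
F10 | step 2 | (2R)-2-[(2S,4S)-2-tert-butyl-4-(2-carboxyethyl)-5-oxo-1,3-dioxolan-4-yl]-12-[(tert-butyldimethylsilyl)oxy]dodecanoic acid | OC(=O)[C@H](CCCCCCCCCCO[Si](C)(C)C(C)(C)C)[C@]1(CCC(=O)O)O[C@H](C(C)(C)C)OC1=O
F11 | step 12 | benzyl (2S)-2-[(1R)-1-(benzyloxycarbonyl)-11-hydroxyundecyl]-5-oxooxolane-2-carboxylate | OCCCCCCCCCC[C@@H](C(=O)OCc1ccccc1)[C@]1(C(=O)OCc2ccccc2)CCC(=O)O1
F12 | step 12 | benzyl (2S)-2-[(1R)-1-(benzyloxycarbonyl)-11-iodoundecyl]-5-oxooxolane-2-carboxylate | ICCCCCCCCCC[C@@H](C(=O)OCc1ccccc1)[C@]1(C(=O)OCc2ccccc2)CCC(=O)O1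
F13 | step 12 | (2R)-4-(benzyloxy)-2-hydroxy-4-oxobutanoic acid | OC(=O)[C@H](O)CC(=O)OCc1ccccc1
F14 | step 12 | benzyl (2S)-2-[(1R)-1-(benzyloxycarbonyl)-11-{[(2R)-4-(benzyloxy)-2-hydroxy-4-oxobutanoyl]oxy}undecyl]-5-oxooxolane-2-carboxylate | O=C(OCc1ccccc1)C[C@@H](O)C(=O)OCCCCCCCCCC[C@@H](C(=O)OCc1ccccc1)[C@]1(C(=O)OCc2ccccc2)CCC(=O)O1
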